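**Plan**

1. Cuts (germacrane numbering): the O8 acyl bond and the C1–C10 epoxide oxygen; then C11=C13 and the lactone O6–C12 bond; then C7–C11 (enolate alkylation) and C8–C9 with C6–C1 re-formed (retro-oxy-Cope). This leads back to a cyclohexenol built from (S)-isopiperitenone and a Z-2-alkoxyvinyl anion.
2. Enabling feature: C1–C6 with the Z C4=C5 alkene are a 3-methylcyclohex-2-enol ring, and O=C6–C7–C8–C9–C10=C1 is an oxy-Cope retron, so the ten-membered ring is a four-atom expansion of the terpene ring.
3. Forward order: six-membered ring from (R)-limonene → 1,2-adduct → ten-membered ring by anionic oxy-Cope with C7 alkylation in the same flask → γ-lactone ring → C13 methylene → C8 ester → epoxide ring last.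
4. Stereochemistry: the limonene centre directs the carbinol; the chair [3,3] shift carries both to C8; the potassium-chelated enolate sets C7; peripheral hydride sets C6 and peripheral peracid sets C1/C10; the side chain comes from a Katsuki–Sharpless epoxidation of angelyl alcohol.
5. The enol ether is Z by design: its lithium reagent is stable, and in the chair it puts O8 axial on the C14 face, so that outer-face alkylation gives the C7/C8 relation of the target. This choice fixes the (R)-limonene series.

Key step: step 5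

Remark: ring positions carry germacrane numbers throughout (C6 lactone carbinol, C7 ring fusion, C8 ester carbinol, C1–C10 epoxide); α and β mean below and above the ring as usually drawn with C14 up.

**Route**

Step 1
Reactants: 1 (R)-(+)-limonene
Product: 2 (S)-isopiperitenone [(6S)-3-methyl-6-(prop-1-en-2-yl)cyclohex-2-en-1-one]
Conditions: t-BuOOH, Cr(CO)6 (cat.), MeCN, reflux
Reagents that add atoms: tert-butyl hydroperoxide, CC(C)(C)OO
Why: Chromium-catalysed allylic oxidation with tert-butyl hydroperoxide should turn the ring CH2 next to the unsubstituted alkene carbon into the conjugated ketone without touching the limonene stereocentre or the isopropenyl group, the regioisomeric enone (carvone) being removed by chromatography; no new stereocentre is formed.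

Step 2
Reactants: 3 4-methoxybenzyl alcohol
Product: 8 4-methoxybenzyl ethynyl ether, via potassium 4-methoxybenzyl oxide 4 (not isolated), via (E)-1,2-dichlorovinyl 4-methoxybenzyl ether 5 (not isolated), via chloroethynyl 4-methoxybenzyl ether 6 (not isolated), via lithium (4-methoxybenzyloxy)ethynide 7 (not isolated)
Conditions: KH, THF, 0 °C; Cl2C=CHCl, −50 °C → rt; n-BuLi, −78 → −40 °C; H2O, −78 °C
Reagents that add atoms: trichloroethylene, ClC=C(Cl)Cl
Why: One-flask ynol ether synthesis in which the potassium alkoxide adds anti to dichloroacetylene (formed from trichloroethylene by base), and n-BuLi then brings about elimination of LiCl to the chloroalkyne and chlorine–lithium exchange to the lithium alkynyl ether that is protonated at −78 °C; no stereocentre is involved, and the benzylic ynol ether is kept cold and used at once because such ethers rearrange on warming.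

Step 3
Reactants: 8 4-methoxybenzyl ethynyl ether
Product: 9 (Z)-tributyl[2-(4-methoxybenzyloxy)ethenyl]stannane
Conditions: Bu3SnH, Et3B (cat.), air, hexane, 0 °C
Reagents that add atoms: tributyltin hydride, CCCC[SnH](CCCC)CCCC
Why: Radical hydrostannation: the stannyl radical adds to the terminal alkyne carbon and the α-alkoxyvinyl radical takes up hydrogen anti to tin, so the kinetic product at 0 °C should be the Z β-stannyl enol ether, as in the preparation of the ethyl analogue; no stereocentre is formed.

Step 4
Reactants: 9 (Z)-tributyl[2-(4-methoxybenzyloxy)ethenyl]stannane, 2 (S)-isopiperitenone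
Product: 11 (1S,6S)-1-[(Z)-2-(4-methoxybenzyloxy)ethenyl]-3-methyl-6-(prop-1-en-2-yl)cyclohex-2-en-1-ol, via (Z)-2-(4-methoxybenzyloxy)ethenyllithium 10 (not isolated)
Conditions: n-BuLi, THF, −78 °C; then 2, −78 °C; H2O
Reagents that add atoms: none
Why: Tin–lithium exchange with retention gives the Z β-alkoxyvinyllithium, which is held by internal O–Li coordination and cannot lose alkoxide by anti elimination as an E reagent would, and its 1,2-addition to the enone should take the carbonyl face opposite the pseudo-equatorial isopropenyl group, which sets the carbinol centre as S with the two alkenyl groups trans and the hydroxyl cis to isopropenyl; the work-up stays non-acidic because the adduct is an acid-labile enol ether.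

Step 5
Reactants: 11 (1S,6S)-1-[(Z)-2-(4-methoxybenzyloxy)ethenyl]-3-methyl-6-(prop-1-en-2-yl)cyclohex-2-en-1-ol, 12 methyl bromoacetate
Product: 15 methyl 2-[(1R,3Z,7E,10R)-10-(4-methoxybenzyloxy)-4,8-dimethyl-2-oxocyclodeca-3,7-dien-1-yl]acetate, via potassium cyclohexenolate 13 (not isolated), via potassium cyclodecadienolate 14 (not isolated)
Conditions: KN(SiMe3)2, THF, 0 °C → rt (no crown ether); then 12, −78 → −40 °C
Reagents that add atoms: none
Why: KN(SiMe3)2 forms potassium alkoxide 13, whose charge weakens the doubly allylic C6–C1 ring bond and drives a [3,3] shift in which the enol-ether CH (C8) bonds to the isopropenyl CH2 (C9) while C6–C1 breaks, and the resulting enolate 14 is alkylated at C7 by bromoacetate 12 in the same flask (C7–C11). The closest known reaction type is the anionic oxy-Cope ring expansion of trans-1,2-dialkenylcyclohexanols to cyclodec-5-enones with capture of the enolate by an alkyl halide. The ten-membered ring is not closed end to end but arises by a four-atom expansion of the six-membered ring through a six-centre chair transition state, the cyclohexene alkene becoming the Z C4=C5 bond and the equatorial ring bonds giving the E C1=C10 alkene and the E-configured ring enolate. C8 is set by suprafacial transfer of the (1S,6S) carbinol chirality through this chair, in which the Z ether oxygen sits axial, syn to the alkoxide oxygen and bridged to it by K+, which leads to 8R. C7 is set when the K+-chelated enolate, still in the conformation in which it is born, is alkylated on its outer face, anti to C9 and away from the transannular C1=C10 bond, which places C11 cis to O8 (7R). The step needs chair over boat, C-alkylation faster than loss of the C8 alkoxide and no inversion of the enolate conformation, which the trans-diequatorial alkenyl groups, the crown-free chelate that holds the C8–O bond near the nodal plane of the enolate, and alkylation at −78 °C should secure.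

Step 6
Reactants: 15 methyl 2-[(1R,3Z,7E,10R)-10-(4-methoxybenzyloxy)-4,8-dimethyl-2-oxocyclodeca-3,7-dien-1-yl]acetate
Product: 17 (3aR,4R,6E,10Z,11aR)-4-(4-methoxybenzyloxy)-6,10-dimethyl-3a,4,5,8,9,11a-hexahydrocyclodeca[b]furan-2(3H)-one, via 6R hydroxy ester 16 (not isolated)
Conditions: NaBH4, CeCl3·7H2O, MeOH, −78 → −20 °C; then 1,8-diazabicyclo[5.4.0]undec-7-ene (cat.), PhMe, rt
Reagents that add atoms: none
Why: Luche 1,2-reduction followed by base-catalysed lactonisation: in the methanol-solvated, non-chelated enone the C6 carbonyl should point away from the C8 ether oxygen, so that hydride from the ring periphery gives the 6R (6α) allylic alcohol, anti to O8 and with its oxygen trans to the C7 acetate arm, which then closes the trans-fused γ-lactone by 5-exo-trig acyl substitution with retention at C6.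

Step 7
Reactants: 17 (3aR,4R,6E,10Z,11aR)-4-(4-methoxybenzyloxy)-6,10-dimethyl-3a,4,5,8,9,11a-hexahydrocyclodeca[b]furan-2(3H)-one
Product: 21 (3aR,4R,6E,10Z,11aR)-4-(4-methoxybenzyloxy)-6,10-dimethyl-3-methylidene-3a,4,5,8,9,11a-hexahydrocyclodeca[b]furan-2(3H)-one, via lithium lactone enolate 18 (not isolated), via Mannich base 19 (not isolated), via trimethylammonium iodide 20 (not isolated)
Conditions: LiN(iPr)2, THF, −78 °C; Me2N=CH2 I, −78 °C → rt; MeI, MeOH, rt; NaHCO3, H2O/CH2Cl2, rt
Reagents that add atoms: dimethylmethyleneiminium iodide, C=[N+](C)C.[I-]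
Why: Mannich α-methylenation: the lithium lactone enolate adds to the iminium salt at C11, and N-methylation followed by E1cB loss of trimethylamine gives the exocyclic C11=C13 alkene, so that C11 ends sp2 and carries no stereocentre while C7, which is not enolisable, is untouched.

Step 8
Reactants: 21 (3aR,4R,6E,10Z,11aR)-4-(4-methoxybenzyloxy)-6,10-dimethyl-3-methylidene-3a,4,5,8,9,11a-hexahydrocyclodeca[b]furan-2(3H)-one
Product: 22 (3aR,4R,6E,10Z,11aR)-4-hydroxy-6,10-dimethyl-3-methylidene-3a,4,5,8,9,11a-hexahydrocyclodeca[b]furan-2(3H)-one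
Conditions: DDQ, CH2Cl2/pH 7 buffer, 0 °C
Reagents that add atoms: none
Why: Oxidative cleavage of the 4-methoxybenzyl ether by DDQ (benzylic hydride abstraction, then hydrolysis of the oxocarbenium ion) should free the C8 alcohol with retention and leave the trisubstituted alkenes and the methylene lactone untouched.

Step 9
Reactants: 23 angelic acid
Product: 24 (Z)-2-methylbut-2-en-1-ol
Conditions: LiAlH4, Et2O, 0 °C → rt
Reagents that add atoms: none
Why: Hydride reduction of the carboxylic acid by LiAlH4 in ether should give the allylic alcohol by 1,2-reduction with the Z geometry kept; no stereocentre is formed.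

Step 10
Reactants: 24 (Z)-2-methylbut-2-en-1-ol
Product: 25 [(2R,3S)-2,3-dimethyloxiran-2-yl]methanol
Conditions: Ti(OiPr)4 (cat.), D-(−)-diethyl tartrate (cat.), t-BuOOH, 4 Å molecular sieves, CH2Cl2, −20 °C
Reagents that add atoms: tert-butyl hydroperoxide, CC(C)(C)OO
Why: Katsuki–Sharpless asymmetric epoxidation: with D-(−)-diethyl tartrate the titanium-bound peroxide should be delivered to the alkene face that gives the (2R,3S)-epoxy alcohol, the cis relation of CH2OH and the C3 methyl following from the Z alkene.

Step 11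
Reactants: 25 [(2R,3S)-2,3-dimethyloxiran-2-yl]methanol
Product: 26 (2S,3S)-2,3-dimethyloxirane-2-carboxylic acid
Conditions: RuCl3·3H2O (cat.), NaIO4, MeCN/EtOAc/H2O, 0 °C → rt
Reagents that add atoms: water, O
Why: Ruthenium tetroxide oxidation (catalytic RuCl3 with NaIO4) takes the primary alcohol through the aldehyde hydrate to the acid without opening the epoxide; both stereocentres are untouched and C2 becomes S only through the change in CIP priority.

Step 12
Reactants: 22 (3aR,4R,6E,10Z,11aR)-4-hydroxy-6,10-dimethyl-3-methylidene-3a,4,5,8,9,11a-hexahydrocyclodeca[b]furan-2(3H)-one, 26 (2S,3S)-2,3-dimethyloxirane-2-carboxylic acid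
Product: 28 (3aR,4R,6E,10Z,11aR)-6,10-dimethyl-3-methylidene-2-oxo-2,3,3a,4,5,8,9,11a-octahydrocyclodeca[b]furan-4-yl (2S,3S)-2,3-dimethyloxirane-2-carboxylate, via mixed anhydride 27 (not isolated)
Conditions: 26, 2,4,6-Cl3C6H2COCl, Et3N, THF, rt; then 22, 4-(dimethylamino)pyridine, PhMe, rt → 40 °C
Reagents that add atoms: none
Why: Yamaguchi esterification: the mixed anhydride of the non-enolisable epoxy acid should acylate the hindered C8 alcohol at the epoxy-acid carbonyl under 4-(dimethylamino)pyridine catalysis, with retention at C8 and at both oxirane carbons.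

Step 13
Reactants: 28 (3aR,4R,6E,10Z,11aR)-6,10-dimethyl-3-methylidene-2-oxo-2,3,3a,4,5,8,9,11a-octahydrocyclodeca[b]furan-4-yl (2S,3S)-2,3-dimethyloxirane-2-carboxylate
Product: 29 CNP0165580.1 [1β,10α-epoxy-8β-((2S,3S)-2,3-dimethyloxirane-2-carbonyloxy)germacra-4Z,11(13)-dien-12,6α-olide]
Conditions: mCPBA, NaHCO3, CH2Cl2, 0 °C
Reagents that add atoms: 3-chloroperoxybenzoic acid, OOC(=O)c1cccc(Cl)c1
Why: Prilezhaev epoxidation: the peracid should choose the electron-rich trisubstituted C1=C10 bond over the C4=C5 bond (deactivated by the allylic lactone oxygen) and the electron-poor methylene lactone, and attack the outer face of the E alkene in the conformer that has C14 on the side of O8, which gives the 1R,10R (1β,10α) epoxide.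

**Compound list**

1 | (R)-(+)-limonene | CC1=CC[C@@H](CC1)C(C)=C | starting material
2 | (S)-isopiperitenone [(6S)-3-methyl-6-(prop-1-en-2-yl)cyclohex-2-en-1-one] | CC1=CC(=O)[C@@H](CC1)C(C)=C | intermediate
3 | 4-methoxybenzyl alcohol | COc1ccc(CO)cc1 | starting material
4 | potassium 4-methoxybenzyl oxide | COc1ccc(C[O-])cc1.[K+] | intermediate
5 | (E)-1,2-dichlorovinyl 4-methoxybenzyl ether | COc1ccc(CO/C(Cl)=C\Cl)cc1 | intermediate
6 | chloroethynyl 4-methoxybenzyl ether | COc1ccc(COC#CCl)cc1 | intermediate
7 | lithium (4-methoxybenzyloxy)ethynide | COc1ccc(COC#[C-])cc1.[Li+] | intermediate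
8 | 4-methoxybenzyl ethynyl ether | COc1ccc(COC#C)cc1 | intermediate
9 | (Z)-tributyl[2-(4-methoxybenzyloxy)ethenyl]stannane | CCCC[Sn](CCCC)(CCCC)/C=C\OCc1ccc(OC)cc1 | intermediate
10 | (Z)-2-(4-methoxybenzyloxy)ethenyllithium | [Li]/C=C\OCc1ccc(OC)cc1 | intermediate
11 | (1S,6S)-1-[(Z)-2-(4-methoxybenzyloxy)ethenyl]-3-methyl-6-(prop-1-en-2-yl)cyclohex-2-en-1-ol | CC1=C[C@@](O)(/C=C\OCc2ccc(OC)cc2)[C@@H](CC1)C(C)=C | intermediate
12 | methyl bromoacetate | COC(=O)CBr | starting material
13 | potassium (1S,6S)-1-[(Z)-2-(4-methoxybenzyloxy)ethenyl]-3-methyl-6-(prop-1-en-2-yl)cyclohex-2-en-1-olate (potassium cyclohexenolate) | CC1=C[C@@]([O-])(/C=C\OCc2ccc(OC)cc2)[C@@H](CC1)C(C)=C.[K+] | intermediate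
14 | potassium enolate of (2Z,6E,9R)-9-(4-methoxybenzyloxy)-3,7-dimethylcyclodeca-2,6-dien-1-one (potassium cyclodecadienolate; O–C6=C7, C5 trans to C8) | [K+].[O-]/C1=C\[C@H](OCc2ccc(OC)cc2)C/C(C)=C/CC/C(C)=C\1 | intermediate
15 | methyl 2-[(1R,3Z,7E,10R)-10-(4-methoxybenzyloxy)-4,8-dimethyl-2-oxocyclodeca-3,7-dien-1-yl]acetate (7R,8R in germacrane numbering) | O=C1/C=C(/C)CC/C=C(\C)C[C@@H](OCc2ccc(OC)cc2)[C@H]1CC(=O)OC | intermediate
16 | methyl 2-[(1S,2R,3Z,7E,10R)-2-hydroxy-10-(4-methoxybenzyloxy)-4,8-dimethylcyclodeca-3,7-dien-1-yl]acetate (6R hydroxy ester; C7 arrangement as in 15) | O[C@@H]1/C=C(/C)CC/C=C(\C)C[C@@H](OCc2ccc(OC)cc2)[C@H]1CC(=O)OC | intermediate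
17 | (3aR,4R,6E,10Z,11aR)-4-(4-methoxybenzyloxy)-6,10-dimethyl-3a,4,5,8,9,11a-hexahydrocyclodeca[b]furan-2(3H)-one | C1C(=O)O[C@@H]2/C=C(/C)CC/C=C(\C)C[C@@H](OCc3ccc(OC)cc3)[C@@H]12 | intermediate
18 | lithium enolate of lactone 17 (C12–O, C11=C12) | C1=C([O-])O[C@@H]2/C=C(/C)CC/C=C(\C)C[C@@H](OCc3ccc(OC)cc3)[C@@H]12.[Li+] | intermediate
19 | (3aR,4R,6E,10Z,11aR)-3-[(dimethylamino)methyl]-4-(4-methoxybenzyloxy)-6,10-dimethyl-3a,4,5,8,9,11a-hexahydrocyclodeca[b]furan-2(3H)-one (Mannich base, C3 epimers) | CN(C)CC1C(=O)O[C@@H]2/C=C(/C)CC/C=C(\C)C[C@@H](OCc3ccc(OC)cc3)[C@@H]12 | intermediate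
20 | N-methyl quaternary ammonium iodide of 19 (trimethylammonium iodide) | C[N+](C)(C)CC1C(=O)O[C@@H]2/C=C(/C)CC/C=C(\C)C[C@@H](OCc3ccc(OC)cc3)[C@@H]12.[I-] | intermediate
21 | (3aR,4R,6E,10Z,11aR)-4-(4-methoxybenzyloxy)-6,10-dimethyl-3-methylidene-3a,4,5,8,9,11a-hexahydrocyclodeca[b]furan-2(3H)-one | C=C1C(=O)O[C@@H]2/C=C(/C)CC/C=C(\C)C[C@@H](OCc3ccc(OC)cc3)[C@@H]12 | intermediate
22 | (3aR,4R,6E,10Z,11aR)-4-hydroxy-6,10-dimethyl-3-methylidene-3a,4,5,8,9,11a-hexahydrocyclodeca[b]furan-2(3H)-one | C=C1C(=O)O[C@@H]2/C=C(/C)CC/C=C(\C)C[C@@H](O)[C@@H]12 | intermediate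
23 | angelic acid [(Z)-2-methylbut-2-enoic acid] | C/C=C(/C)C(=O)O | starting material
24 | (Z)-2-methylbut-2-en-1-ol | C/C=C(/C)CO | intermediate
25 | [(2R,3S)-2,3-dimethyloxiran-2-yl]methanol | OC[C@@]1(C)O[C@H]1C | intermediate
26 | (2S,3S)-2,3-dimethyloxirane-2-carboxylic acid | OC(=O)[C@@]1(C)O[C@H]1C | intermediate
27 | (2S,3S)-2,3-dimethyloxirane-2-carboxylic 2,4,6-trichlorobenzoic anhydride (mixed anhydride) | O=C(OC(=O)c1c(Cl)cc(Cl)cc1Cl)[C@@]2(C)O[C@H]2C | intermediate
28 | (3aR,4R,6E,10Z,11aR)-6,10-dimethyl-3-methylidene-2-oxo-2,3,3a,4,5,8,9,11a-octahydrocyclodeca[b]furan-4-yl (2S,3S)-2,3-dimethyloxirane-2-carboxylate | C=C1C(=O)O[C@@H]2/C=C(/C)CC/C=C(\C)C[C@@H](OC(=O)[C@@]3(C)O[C@H]3C)[C@@H]12 | intermediate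
29 | CNP0165580.1 [1β,10α-epoxy-8β-((2S,3S)-2,3-dimethyloxirane-2-carbonyloxy)germacra-4Z,11(13)-dien-12,6α-olide; 1R,6R,7R,8R,10R] | C=C1C(=O)O[C@@H]2/C=C(/C)CC[C@H]3O[C@]3(C)C[C@@H](OC(=O)[C@@]3(C)O[C@H]3C)[C@@H]12 | target

**Count and risks**

Total steps: 13. Longest linear sequence: 9 steps (steps 2, 3, 4, 5, 6, 7, 8, 12 and 13, from 4-methoxybenzyl alcohol).

Step 5 (most likely to fail). The enolate may lose the C8 alkoxide (E1cB), may invert its conformation before it is alkylated (poor facial selectivity at C7), or the rearrangement may pass through a boat. The fallback separates rearrangement from bond formation; it sets out from 11 and comes back at 15. The rearrangement is run alone, enolate 14 is protonated at −78 °C, and the ketone (2Z,6E,9R)-9-(4-methoxybenzyloxy)-3,7-dimethylcyclodeca-2,6-dien-1-one F1 is isolated. Kinetic deprotonation at C7 with LiN(SiMe3)2 in THF at −78 °C then gives its lithium enolate F2, in which lithium is chelated between the enolate oxygen and O8. Alkylation of this chelate with 12, anti to C9, should give 15.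

Step 6. Hydride may add to the other carbonyl face (poor facial selectivity), which would lead to the 6S alcohol and the cis-fused lactone. The fallback uses the opposite selectivity on purpose and then inverts C6; it sets out from 15 and comes back at 17. Chelation-controlled reduction with Zn(BH4)2 in Et2O at −78 °C should give the 6S hydroxy ester F3, which is kept cold and neutral. Mitsunobu esterification (4-nitrobenzoic acid, PPh3, DIAD) inverts C6 to the 6R 4-nitrobenzoate F4. K2CO3 in MeOH removes the benzoate, and the liberated 6R alkoxide closes lactone 17.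

Step 3. The benzylic ynol ether may rearrange on warming, and the Z geometry may be eroded by reversible stannyl-radical addition. The fallback reaches the vinyllithium without an ynol ether or tin; it sets out from 3 and comes back at 10, which then enters step 4. Transfer vinylation of 3 (ethyl vinyl ether, Pd(OAc)2, 1,10-phenanthroline) gives 4-methoxybenzyl vinyl ether F5. Bromine addition at −78 °C gives 1,2-dibromoethyl 4-methoxybenzyl ether F6, and dehydrobromination with iPr2NEt gives (Z)-2-bromovinyl 4-methoxybenzyl ether F7. Bromine–lithium exchange with t-BuLi in Et2O at −78 °C then gives vinyllithium 10.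

Further compounds
F1 | step 5 | (2Z,6E,9R)-9-(4-methoxybenzyloxy)-3,7-dimethylcyclodeca-2,6-dien-1-one | O=C1/C=C(/C)CC/C=C(\C)C[C@@H](OCc2ccc(OC)cc2)C1
F2 | step 5 | lithium enolate of F1 (O–C6=C7, C5 trans to C8) | [Li+].[O-]/C1=C\[C@H](OCc2ccc(OC)cc2)C/C(C)=C/CC/C(C)=C\1
F3 | step 6 | methyl 2-[(1S,2S,3Z,7E,10R)-2-hydroxy-10-(4-methoxybenzyloxy)-4,8-dimethylcyclodeca-3,7-dien-1-yl]acetate (6S hydroxy ester) | O[C@H]1/C=C(/C)CC/C=C(\C)C[C@@H](OCc2ccc(OC)cc2)[C@H]1CC(=O)OC
F4 | step 6 | 4-nitrobenzoate of 6R hydroxy ester 16 | O=C(O[C@@H]1/C=C(/C)CC/C=C(\C)C[C@@H](OCc2ccc(OC)cc2)[C@H]1CC(=O)OC)c1ccc(cc1)[N+](=O)[O-]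
F5 | step 3 | 4-methoxybenzyl vinyl ether | COc1ccc(COC=C)cc1
F6 | step 3 | 1,2-dibromoethyl 4-methoxybenzyl ether | COc1ccc(COC(Br)CBr)cc1
F7 | step 3 | (Z)-2-bromovinyl 4-methoxybenzyl ether | COc1ccc(CO/C=C\Br)cc1
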